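**Plan**

- The target has two arenes joined by a CH2–CO–CH2 chain. Ring A is numbered C1 (CO2Me), C2 (chain CH2), C3 (OH), C5 (CH3); ring B is the chlorodimethoxyphenol. There are no stereocentres, so no stereochemistry has to be set.
- After unmasking the ketone (dioxolane) and the ring B phenol (methoxymethyl ether), ring A is cut at C6–C1 and C2–C3. This gives a vinylketene silyl acetal (C3–C6 plus the methyl) and a β-nitroacrylate (C1, C2) that already carries the chain and ring B.
- The enabling feature is that the C3–OH is meta to the C1 ester with the C2 chain between them. A nitro group on C2 reverses the dienophile polarity, so the diene CH2 bonds to C1 and the ketene acetal carbon to C2; nitrous acid and methoxytrimethylsilane are then lost.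
- The nitroacrylate is cut at its C=C (Henry reaction with methyl glyoxylate, then dehydration). The nitroalkane is cut at CH2–CH2NO2 (palladium-catalysed allylation of nitromethane) and at aryl–CH2 (ortho-lithiation and allylation of the ring B ether).
- Forward: ring B phenol, then chain growth to the ketal-protected nitroalkane, then the nitroacrylate; ring A is built last by cycloaddition–aromatisation, and one acid step unmasks the target.

Key step: step 10

Assumption: 2-chloro-1,3-dimethoxybenzene (1) is taken as a purchased compound, and methyl glyoxylate (12) is used freshly distilled from its commercial polymeric or hemiacetal form.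

Remark: the nitro group must sit two carbons from the masked ketone carbon, so nitromethane is joined by allylic substitution on a 2-substituted allyl unit; conjugate addition of nitromethane to a vinyl ketone would give a chain one carbon too long.

**Route**

Step 1
Reactants: 1 2-chloro-1,3-dimethoxybenzene
Product: 3 4-chloro-3,5-dimethoxyphenol, via arylboronic pinacol ester 2 (not isolated)
Conditions: [Ir(OMe)(cod)]2 (1.5 mol%), 4,4'-di-tert-butyl-2,2'-bipyridine (3 mol%), B2pin2 (1.0 equiv), THF, 80 °C; then KHSO5 (Oxone, 2KHSO5·KHSO4·K2SO4), acetone–H2O, rt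
Reagents that add atoms: potassium peroxymonosulfate (Oxone), [K+].[O-]S(=O)(=O)OO
Why: Iridium-catalysed C–H borylation is sterically governed, so only the C–H para to chlorine (the one with no ortho substituent) should be borylated, and ipso-oxidation of the boronate in the same pot should give the symmetric phenol.

Step 2
Reactants: 3 4-chloro-3,5-dimethoxyphenol
Product: 4 2-chloro-1,3-dimethoxy-5-(methoxymethoxy)benzene
Conditions: MOMCl, i-Pr2NEt, CH2Cl2, 0 °C → rt
Reagents that add atoms: chloromethyl methyl ether, COCCl
Why: O-alkylation of the phenol (methoxymethyl protection) installs a group that directs the ortho-lithiation of step 3 and falls in the final acid step.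

Step 3
Reactants: 4 2-chloro-1,3-dimethoxy-5-(methoxymethoxy)benzene; 5 3-chloro-2-(chloromethyl)prop-1-ene
Product: 7 2-chloro-4-[2-(chloromethyl)prop-2-en-1-yl]-1,3-dimethoxy-5-(methoxymethoxy)benzene, via ortho-lithiated arene 6 (not isolated)
Conditions: n-BuLi, THF, 0 °C; then CuBr·SMe2 (10 mol%), 5 (3 equiv), −78 °C → rt
Reagents that add atoms: none
Why: Directed ortho-metalation should occur at the position flanked by the methoxymethoxy and methoxy groups (both such sites are equivalent, and chlorine has no ortho hydrogen, so no benzyne can form), and copper-catalysed allylic substitution on the symmetric bis-chloride in excess gives the same product by SN2 or SN2' attack.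

Step 4
Reactants: 7 2-chloro-4-[2-(chloromethyl)prop-2-en-1-yl]-1,3-dimethoxy-5-(methoxymethoxy)benzene; 8 nitromethane
Product: 9 2-chloro-1,3-dimethoxy-5-(methoxymethoxy)-4-(2-methylidene-4-nitrobutyl)benzene
Conditions: Pd(PPh3)4 (5 mol%), Cs2CO3 (1.5 equiv), 8 (large excess, co-solvent), THF, rt → 40 °C
Reagents that add atoms: none
Why: Tsuji–Trost allylic alkylation through a symmetric 2-substituted π-allylpalladium complex has no regiochemical issue, the zerovalent palladium catalyst favours C- over O-allylation of the nitronate, and excess nitromethane should suppress double allylation.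

Step 5
Reactants: 9 2-chloro-1,3-dimethoxy-5-(methoxymethoxy)-4-(2-methylidene-4-nitrobutyl)benzene
Product: 10 1-[3-chloro-2,4-dimethoxy-6-(methoxymethoxy)phenyl]-4-nitrobutan-2-one
Conditions: K2OsO4·2H2O (2 mol%), NaIO4 (3 equiv), THF–H2O, rt (no amine additive)
Reagents that add atoms: sodium periodate, [Na+].[O-]I(=O)(=O)=O
Why: Lemieux–Johnson oxidative cleavage of the 1,1-disubstituted alkene runs under near-neutral, base-free conditions, which the β-nitro ketone (prone to lose nitrous acid with base) and the electron-rich arene should tolerate.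

Step 6
Reactants: 10 1-[3-chloro-2,4-dimethoxy-6-(methoxymethoxy)phenyl]-4-nitrobutan-2-one
Product: 11 2-{[3-chloro-2,4-dimethoxy-6-(methoxymethoxy)phenyl]methyl}-2-(2-nitroethyl)-1,3-dioxolane
Conditions: TMSOCH2CH2OTMS (2 equiv), TMSOTf (5 mol%), CH2Cl2, −78 → −20 °C; pyridine quench
Reagents that add atoms: 1,2-bis(trimethylsilyloxy)ethane, C[Si](C)(C)OCCO[Si](C)(C)C
Why: Silyl-triflate-catalysed ketalisation with the bis-silyl glycol (Noyori conditions) forms the dioxolane at low temperature without protic acid or base, so the methoxymethyl ether and the β-nitro ketone should both survive.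

Step 7
Reactants: 11 2-{[3-chloro-2,4-dimethoxy-6-(methoxymethoxy)phenyl]methyl}-2-(2-nitroethyl)-1,3-dioxolane; 12 methyl glyoxylate
Product: 13 methyl 4-(2-{[3-chloro-2,4-dimethoxy-6-(methoxymethoxy)phenyl]methyl}-1,3-dioxolan-2-yl)-2-hydroxy-3-nitrobutanoate (racemic mixture of diastereomers)
Conditions: Et3N (0.2 equiv), THF, 0 °C → rt
Reagents that add atoms: none
Why: Henry (nitroaldol) addition of the primary nitronate to the highly electrophilic glyoxylate aldehyde proceeds under mild amine catalysis; the two new stereocentres form unselectively and are both erased in step 8.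

Step 8
Reactants: 13 methyl 4-(2-{[3-chloro-2,4-dimethoxy-6-(methoxymethoxy)phenyl]methyl}-1,3-dioxolan-2-yl)-2-hydroxy-3-nitrobutanoate
Product: 15 methyl (E)-4-(2-{[3-chloro-2,4-dimethoxy-6-(methoxymethoxy)phenyl]methyl}-1,3-dioxolan-2-yl)-3-nitrobut-2-enoate, via nitro mesylate 14 (not isolated)
Conditions: MsCl (1.2 equiv), Et3N (3 equiv), CH2Cl2, −78 → −20 °C
Reagents that add atoms: none
Why: Mesylation followed by E1cB elimination through the nitronate should give the β-nitroacrylate with nitro and ester trans (the more stable E isomer), the low temperature limiting base-induced deconjugation.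

Step 9
Reactants: 16 methyl 3-methylbut-2-enoate
Product: 18 (1Z)-1-methoxy-3-methyl-1-(trimethylsilyloxy)buta-1,3-diene (geometry of no consequence), via lithium dienolate 17 (not isolated)
Conditions: LiN(i-Pr)2 (commercial solution), THF, −78 °C; then TMSCl, −78 °C → rt; pentane, filtration, distillation
Reagents that add atoms: chlorotrimethylsilane, C[Si](C)(C)Cl
Why: γ-Deprotonation of the senecioate gives the extended enolate, and O-silylation (vinylketene silyl acetal formation) delivers the 1,1-dioxygenated diene.

Step 10
Reactants: 15 methyl (E)-4-(2-{[3-chloro-2,4-dimethoxy-6-(methoxymethoxy)phenyl]methyl}-1,3-dioxolan-2-yl)-3-nitrobut-2-enoate; 18 (1Z)-1-methoxy-3-methyl-1-(trimethylsilyloxy)buta-1,3-diene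
Product: 22 methyl 2-({2-[(3-chloro-2,4-dimethoxy-6-(methoxymethoxy)phenyl)methyl]-1,3-dioxolan-2-yl}methyl)-3-hydroxy-5-methylbenzoate, via nitro cycloadduct 19 (not isolated), via cyclohexadiene mixed ketal 20 (not isolated), via cross-conjugated dienone 21 (not isolated)
Conditions: 18 (2 equiv), toluene, −20 °C → rt; then DBU (3 equiv), 0 °C → rt; then MeOH, rt; pH 7 buffer work-up
Reagents that add atoms: none
Why: Nitro is a far stronger acceptor than the ester, so the nucleophilic CH2 terminus of 18 should add to the ester-bearing carbon of 15 (C6–C1) and the nitronate carbon then closes onto the oxocarbenium carbon (C2–C3) in a strongly asynchronous normal-demand [4+2] (Diels–Alder) cycloaddition; ring A thus forms as a six-membered carbocycle by intermolecular cycloaddition. DBU then removes the acidic C1–H next to the ester and expels nitrite from C2 (E1cB) to give diene 20. Methanol with DBU removes the silyl group, the mixed ketal at C3 collapses with loss of methoxytrimethylsilane to dienone 21, and this tautomerises irreversibly to the phenol. The closest known reaction type is the Diels–Alder/nitrous acid elimination sequence of β-alkyl-β-nitroacrylates with siloxydienes, together with the aromatising cycloadditions of this same vinylketene acetal with haloquinones. The three stereocentres of 19 (C1, C2, C3) are all destroyed on aromatisation, so no stereocontrol is needed. The selectivity required is regiochemical (nitro against ester as directing group) and is secured by the greater electron demand of nitro, which places OH at C3 meta to the ester with the chain at C2 and the methyl at C5, while the quaternary dioxolane carbon prevents the nitroalkene from isomerising through an enolisable ketone.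

Step 11
Reactants: 22 methyl 2-({2-[(3-chloro-2,4-dimethoxy-6-(methoxymethoxy)phenyl)methyl]-1,3-dioxolan-2-yl}methyl)-3-hydroxy-5-methylbenzoate
Product: 23 methyl 2-[3-(3-chloro-6-hydroxy-2,4-dimethoxyphenyl)-2-oxopropyl]-3-hydroxy-5-methylbenzoate
Conditions: 2 M HCl (aq), THF, rt → 40 °C
Reagents that add atoms: water, O
Why: Acid-catalysed hydrolysis cleaves the dioxolane and the methoxymethyl acetal in one operation, and dilute aqueous conditions keep water as the trap for the oxocarbenium ion so that neither phenol should close to a benzofuran.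

**Compound list**

1 | 2-chloro-1,3-dimethoxybenzene | COc1cccc(OC)c1Cl | starting material
2 | 2-(4-chloro-3,5-dimethoxyphenyl)-4,4,5,5-tetramethyl-1,3,2-dioxaborolane | COc1cc(B2OC(C)(C)C(C)(C)O2)cc(OC)c1Cl | intermediate
3 | 4-chloro-3,5-dimethoxyphenol | COc1cc(O)cc(OC)c1Cl | intermediate
4 | 2-chloro-1,3-dimethoxy-5-(methoxymethoxy)benzene | COCOc1cc(OC)c(Cl)c(OC)c1 | intermediate
5 | 3-chloro-2-(chloromethyl)prop-1-ene | C=C(CCl)CCl | starting material
6 | [3-chloro-2,4-dimethoxy-6-(methoxymethoxy)phenyl]lithium | [Li]c1c(OCOC)cc(OC)c(Cl)c1OC | intermediate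
7 | 2-chloro-4-[2-(chloromethyl)prop-2-en-1-yl]-1,3-dimethoxy-5-(methoxymethoxy)benzene | ClCC(=C)Cc1c(OCOC)cc(OC)c(Cl)c1OC | intermediate
8 | nitromethane | C[N+](=O)[O-] | starting material
9 | 2-chloro-1,3-dimethoxy-5-(methoxymethoxy)-4-(2-methylidene-4-nitrobutyl)benzene | [O-][N+](=O)CCC(=C)Cc1c(OCOC)cc(OC)c(Cl)c1OC | intermediate
10 | 1-[3-chloro-2,4-dimethoxy-6-(methoxymethoxy)phenyl]-4-nitrobutan-2-one | O=C(CC[N+](=O)[O-])Cc1c(OCOC)cc(OC)c(Cl)c1OC | intermediate
11 | 2-{[3-chloro-2,4-dimethoxy-6-(methoxymethoxy)phenyl]methyl}-2-(2-nitroethyl)-1,3-dioxolane | [O-][N+](=O)CCC1(Cc2c(OCOC)cc(OC)c(Cl)c2OC)OCCO1 | intermediate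
12 | methyl glyoxylate | COC(=O)C=O | starting material
13 | methyl 4-(2-{[3-chloro-2,4-dimethoxy-6-(methoxymethoxy)phenyl]methyl}-1,3-dioxolan-2-yl)-2-hydroxy-3-nitrobutanoate (racemic diastereomer mixture) | COC(=O)C(O)C([N+](=O)[O-])CC1(Cc2c(OCOC)cc(OC)c(Cl)c2OC)OCCO1 | intermediate
14 | methyl 4-(2-{[3-chloro-2,4-dimethoxy-6-(methoxymethoxy)phenyl]methyl}-1,3-dioxolan-2-yl)-2-(methanesulfonyloxy)-3-nitrobutanoate (diastereomer mixture) | COC(=O)C(OS(C)(=O)=O)C([N+](=O)[O-])CC1(Cc2c(OCOC)cc(OC)c(Cl)c2OC)OCCO1 | intermediate
15 | methyl (E)-4-(2-{[3-chloro-2,4-dimethoxy-6-(methoxymethoxy)phenyl]methyl}-1,3-dioxolan-2-yl)-3-nitrobut-2-enoate | COC(=O)/C=C(/[N+](=O)[O-])CC1(Cc2c(OCOC)cc(OC)c(Cl)c2OC)OCCO1 | intermediate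
16 | methyl 3-methylbut-2-enoate | COC(=O)C=C(C)C | starting material
17 | lithium 1-methoxy-3-methylbuta-1,3-dien-1-olate | [Li]OC(OC)=CC(C)=C | intermediate
18 | (1Z)-1-methoxy-3-methyl-1-(trimethylsilyloxy)buta-1,3-diene | C=C(C)/C=C(/OC)O[Si](C)(C)C | intermediate
19 | methyl 6-({2-[(3-chloro-2,4-dimethoxy-6-(methoxymethoxy)phenyl)methyl]-1,3-dioxolan-2-yl}methyl)-5-methoxy-3-methyl-6-nitro-5-(trimethylsilyloxy)cyclohex-3-ene-1-carboxylate (diastereomer mixture) | COC(=O)C1CC(C)=CC(OC)(O[Si](C)(C)C)C1([N+](=O)[O-])CC1(Cc2c(OCOC)cc(OC)c(Cl)c2OC)OCCO1 | intermediate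
20 | methyl 2-({2-[(3-chloro-2,4-dimethoxy-6-(methoxymethoxy)phenyl)methyl]-1,3-dioxolan-2-yl}methyl)-3-methoxy-5-methyl-3-(trimethylsilyloxy)cyclohexa-1,4-diene-1-carboxylate (racemic) | COC(=O)C1=C(CC2(Cc3c(OCOC)cc(OC)c(Cl)c3OC)OCCO2)C(OC)(O[Si](C)(C)C)C=C(C)C1 | intermediate
21 | methyl 2-({2-[(3-chloro-2,4-dimethoxy-6-(methoxymethoxy)phenyl)methyl]-1,3-dioxolan-2-yl}methyl)-5-methyl-3-oxocyclohexa-1,4-diene-1-carboxylate | COC(=O)C1=C(CC2(Cc3c(OCOC)cc(OC)c(Cl)c3OC)OCCO2)C(=O)C=C(C)C1 | intermediate
22 | methyl 2-({2-[(3-chloro-2,4-dimethoxy-6-(methoxymethoxy)phenyl)methyl]-1,3-dioxolan-2-yl}methyl)-3-hydroxy-5-methylbenzoate | COC(=O)c1cc(C)cc(O)c1CC1(Cc2c(OCOC)cc(OC)c(Cl)c2OC)OCCO1 | intermediate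
23 | methyl 2-[3-(3-chloro-6-hydroxy-2,4-dimethoxyphenyl)-2-oxopropyl]-3-hydroxy-5-methylbenzoate | COC(=O)c1cc(C)cc(O)c1CC(=O)Cc1c(O)cc(OC)c(Cl)c1OC | target

**Step count and risks**

Total steps: 11. Longest linear sequence: 10 steps (steps 1–8, 10, 11); step 9 is a one-step branch.

Most likely to fail:

1. Step 10. The reaction may stop at the conjugate-addition stage, with silyl transfer to the nitronate outrunning C2–C3 closure at the crowded nitro-bearing carbon, or the nitroalkene may react as a heterodiene with the ketene acetal double bond; either process leaves ring A unformed. The fallback abandons the cycloaddition for an aromatic Claisen route that sets out from allyl chloride 7 and returns to the route at target 23. Purchased methyl 3-hydroxy-5-methylbenzoate F1 would be O-alkylated with 7 (K2CO3, NaI, DMF) to the allyl aryl ether F2. Heating in N,N-diethylaniline at about 190 °C should bring about the [3,3] rearrangement, the meta ester biasing migration to the ortho position between oxygen and ester, to give the 2-allylated phenol F3, which holds the full carbon skeleton with the ketone masked as an exocyclic methylene. Oxidative cleavage (K2OsO4·2H2O, NaIO4, THF–H2O) should then give the methoxymethyl-protected ketone F4, and dilute aqueous HCl in THF removes the methoxymethyl group to reach 23.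

2. Step 4. Double allylation of nitromethane, O-allylation of the nitronate by the allyl chloride and migration of the alkene into conjugation with the arene may erode the mono-C-allylated product. The fallback reverses the polarity (nitrite as nucleophile instead of nitromethane), sets out from ether 4 through its lithio derivative 6, and returns at nitro ketone 10. Quenching 6 with allyl bromide (CuBr·SMe2 cat.) would give the allylarene F5. Oxidative cleavage (K2OsO4·2H2O, NaIO4) gives the arylacetaldehyde F6, addition of CH2=CHMgBr (THF, −78 °C) gives the racemic allylic alcohol F7, and Dess–Martin oxidation gives the benzyl vinyl ketone F8, which is used at once. Conjugate addition of nitrous acid (NaNO2, AcOH, THF, rt) then delivers 10 with the nitro group two carbons from the carbonyl.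

3. Step 11. Under the aqueous acid needed for the methoxymethyl ether, a freed phenol may add to the ketone or its oxocarbenium ion and dehydrate irreversibly to a benzofuran. The fallback unmasks in two chemoselective stages, sets out from 22 and returns at 23. Buffered exchange (pyridinium p-toluenesulfonate, acetone–H2O, 55 °C) should remove only the dioxolane to give the methoxymethyl-protected ketone F9. The aryl methoxymethyl ether is then cleaved under aprotic conditions (TMSOTf, 2,2'-bipyridyl, CH2Cl2, 0 °C; then H2O), where no strong protic acid or heat is present to drive dehydration.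

**Further compounds**

F1 | step 10 | methyl 3-hydroxy-5-methylbenzoate | COC(=O)c1cc(C)cc(O)c1
F2 | step 10 | methyl 3-({2-[(3-chloro-2,4-dimethoxy-6-(methoxymethoxy)phenyl)methyl]prop-2-en-1-yl}oxy)-5-methylbenzoate | COC(=O)c1cc(C)cc(OCC(=C)Cc2c(OCOC)cc(OC)c(Cl)c2OC)c1
F3 | step 10 | methyl 2-{2-[(3-chloro-2,4-dimethoxy-6-(methoxymethoxy)phenyl)methyl]prop-2-en-1-yl}-3-hydroxy-5-methylbenzoate | COC(=O)c1cc(C)cc(O)c1CC(=C)Cc1c(OCOC)cc(OC)c(Cl)c1OC
F4 | step 10 | methyl 2-{3-[3-chloro-2,4-dimethoxy-6-(methoxymethoxy)phenyl]-2-oxopropyl}-3-hydroxy-5-methylbenzoate | COC(=O)c1cc(C)cc(O)c1CC(=O)Cc1c(OCOC)cc(OC)c(Cl)c1OC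
F5 | step 4 | 2-chloro-1,3-dimethoxy-5-(methoxymethoxy)-4-(prop-2-en-1-yl)benzene | C=CCc1c(OCOC)cc(OC)c(Cl)c1OC
F6 | step 4 | 2-[3-chloro-2,4-dimethoxy-6-(methoxymethoxy)phenyl]acetaldehyde | O=CCc1c(OCOC)cc(OC)c(Cl)c1OC
F7 | step 4 | 1-[3-chloro-2,4-dimethoxy-6-(methoxymethoxy)phenyl]but-3-en-2-ol (racemic) | C=CC(O)Cc1c(OCOC)cc(OC)c(Cl)c1OC
F8 | step 4 | 1-[3-chloro-2,4-dimethoxy-6-(methoxymethoxy)phenyl]but-3-en-2-one | C=CC(=O)Cc1c(OCOC)cc(OC)c(Cl)c1OC
F9 | step 11 | methyl 2-{3-[3-chloro-2,4-dimethoxy-6-(methoxymethoxy)phenyl]-2-oxopropyl}-3-hydroxy-5-methylbenzoate | COC(=O)c1cc(C)cc(O)c1CC(=O)Cc1c(OCOC)cc(OC)c(Cl)c1OC
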